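## The problem

Target 25 is a monocyclic cyclobutane. C1 and C2 carry carboxyl groups, each esterified with the secondary hydroxyl of (R)-danshensu (21), and C3 and C4 carry 3,4-dihydroxyphenyl groups. The ring is (1R,2R,3R,4R): the aryl groups are trans, the carboxyls are trans, and each carboxyl is cis to the aryl group on the neighbouring carbon, so the molecule is C2-symmetric and only half of it has to be solved. This is not the stable arrangement. Epimerisation at C1 or C2 leads towards the all-trans isomer, so these centres cannot be set by equilibrating open esters and must not meet base while unconstrained. C3 and C4 cannot epimerise and must be set in absolute terms. Once in place they can hold C1 and C2, because a carboxyl can be tied as a six-membered lactone to an ortho oxygen of the neighbouring aryl group only when the two are cis. The four catechols, two free acids and two α-acyloxy acid centres (from 21) will not survive oxidants, strong base or heat, so they are carried as benzyl ethers and esters to the last step. The feature that opens the key step is that C2, C3 and C4 with their trans aryl groups form a trans-2,3-diarylcyclopropane once C1 is taken out of the ring. C1, with its own carboxyl, is then a carbene carbon on the quaternary cyclopropane carbon, and by symmetry either ring bond that migrates to it gives the same four-membered ring.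

## Retrosynthesis

25 from 24 and 23. The ten O–benzyl bonds of 24 are cut last, by hydrogenolysis. The two aryl C–H bonds ortho to the ring are traced back to the aryl triflates of 23. Benzyl is chosen throughout because one neutral step then releases the whole molecule; the extra ortho oxygen is a temporary handle and leaves as triflate. The forward steps must spare the cyclobutane and reduce a hindered, electron-rich triflate.

23 from 20 and 22. The two acyl C–O bonds to the side chains are cut, giving the C2-symmetric bis-lactone 20 and the protected alcohol 22 (one step from 21). The neighbouring cut, esterification of a free diacid, would first require hydrolysis of simple esters at the epimerisable C1 and C2. In 20 the carboxyls are already aryl esters, activated for transacylation and held cis to their aryl neighbours until they are transferred. The forward reaction must open each lactone with the alkoxide of 22 and trap the released phenoxide before it closes again.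

20 from 18. The two lactone C–O bonds are cut, giving the bis(MOM ether) dimethyl ester 18 by way of bis-phenol 19. A dihydrocoumarin can be fused to a cyclobutane only in the cis sense without prohibitive strain, so closure of both lactones proves and locks the (1R,2R) configuration. It also separates 20 from any epimer, which keeps a free phenol. 20 has the skeleton of a head-to-head coumarin photodimer, a class known to open with nucleophiles. Acid suffices in the forward direction, so no base touches C1 and C2.

18 from 17. The C1–H and C2–H bonds are removed, giving cyclobutene diester 17. The other order, lactonisation first and reduction of the unsaturated bis-lactone, would let the lactones steer both protonations. It is rejected because 17 is a push–pull trans-3,4-diarylcyclobutene that is expected to open to the diene near room temperature, and a free ortho phenol could add to the enediester. 17 is therefore reduced at −78 °C as soon as it is formed. The forward step has to deliver each hydrogen anti to the adjacent aryl group.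

17 from 16. The C1–C4 bond is cut by running a 1,2-shift in reverse. The ring contracts to a trans-2,3-diarylcyclopropane whose quaternary carbon bears one ester and a diazo(methoxycarbonyl)methyl group, compound 16. The [2+2] cuts break two ring bonds and leave C3/C4 to a photochemical event. This cut breaks one bond and takes C3 and C4 from a three-membered ring in which a trans-diaryl unit can be made in one absolute sense. 16 has two stereocentres instead of four. The forward reaction must turn the metal carbene into the ring-expanded alkene faster than it fragments or attacks the nearby aryl group.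

16 from 10. The diazo group is removed (14), then the side-chain carbon by Arndt–Eistert logic (diazoketone 13, acid chloride 12, acid 11), arriving at geminal diester 10. The two esters of 10 are homotopic through the C2 axis, so mono-saponification can give only one acid. In 14 the side-chain methylene is the only enolisable position, so diazo transfer has a single site. The cyclopropane and its two stereocentres are untouched throughout.

10 from 5 and 9. The two ring bonds to one aryl-bearing carbon are cut, giving alkylidenemalonate 5 and the benzylide of chiral sulfonium salt 9. Carbene addition to a stilbene, the neighbouring cut, is poor for 1,2-diarylalkenes and malonate carbenes. The ylide route is stepwise, trans-selective and lets sulfide 7 set the absolute configuration. Both partners come from aldehyde 3: condensation with dimethyl malonate 4 gives 5; reduction to 6, chlorination to 8 and alkylation of 7 give 9. Aldehyde 3 is reached from 2,4,5-trihydroxybenzaldehyde 1 through 2.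

## Roads not taken

Alternative 1: The cut is made at the two ring–aryl bonds. The bis(quinolin-8-yl) amide A2 would be arylated twice with aryl iodide A3 under Pd(OAc)2 and AgOAc, each amide directing palladium to the cis hydrogen of the adjacent methylene, to give A1.
- Merits: the cis relation between each carboxyl and its neighbouring aryl group, the hard part of the target, is exactly what the directing group delivers. The aryl groups need no extra oxygen, and A1 is only a few steps from a resolved four-membered diacid.
- Weak points: the second arylation must occur next to the first aryl group on a substrate that can bind palladium through both amides. Above all, two hindered quinolinyl amides must be removed. Forcing hydrolysis would epimerise C1 and C2 to the all-trans isomer, so activation as N-Boc imides and alcoholysis with 22 would have to work twice without epimerisation.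
- Comparison: this road is clearly shorter than the chosen one. The chosen plan sets against it that the carboxyls are never amides: they reach the coupling as aryl lactones held in the right configuration, and C3/C4 are set by a reagent and not by resolution.

Alternative 2: The cut goes through C3–C4 and C1–C2 at once, back to the linear tetraene A4. On heating, A4 would close by conrotatory 8π and then disrotatory 6π electrocyclisation to the bicyclic diene A5, with trans aryl groups and a cis ring fusion.
- Merits: the cascade needs no reagent and is well known for simple tetraenes.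
- Weak points: A4 needs two Z alkenes made with full control, and nothing sets absolute configuration. The cyclohexadiene of A5 must be cleaved oxidatively in the presence of four electron-rich arenes to remove two carbons. The resulting cis-1,2-dicarbonyl compound then has one centre that must be inverted towards the less stable side.
- Comparison: the chosen plan is longer before its key step, but it controls every centre and has no step that runs against thermodynamics without a lock.

Alternative 3: The cut is the crossed [2+2] one, through C1–C4 and C2–C3, back to stilbene A6 and the fumarate A7 of protected danshensu. Irradiation of A6 with A7 would give, through a sandwich exciplex in which each ester lies over an aryl ring, the cyclobutane A8, which is identical with 24.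
- Merits: this is by far the shortest road. One photochemical step sets the relative configuration of all four ring centres, the side chains are already in place, and one hydrogenolysis remains.
- Weak points: facial selectivity rests only on stereocentres three bonds from the alkene and will probably give both (1R,2R,3R,4R) and (1S,2S,3S,4S) rings. A6 can isomerise and self-dimerise, maleate-derived isomers can leak in, and the diastereomers are large and very similar.
- Comparison: if that separation were easy, this road would be better than the chosen one in length and convergence. The chosen plan sets against it only that the ring configuration is fixed by a chiral reagent at the cyclopropane stage and carried through stereospecific steps, at roughly three times the number of operations.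

Key step: step 11

Assumption: alkylation of 7 is taken to occur on the exo lone pair of sulfur and the derived ylide is taken to give the (2S,3S) cyclopropane; if the sense of induction proves opposite, the enantiomer of 7 is used and nothing else changes.

Abbreviation used in the steps: Ar = 4,5-bis(benzyloxy)-2-(methoxymethoxy)phenyl.

Step 1
Reactants: 1 2,4,5-trihydroxybenzaldehyde
Product: 2 4,5-bis(benzyloxy)-2-hydroxybenzaldehyde
Conditions: BnBr (2.05 equiv), K2CO3 (2.1 equiv), DMF, 0 °C → rt, argon
Reagents that add atoms: benzyl bromide, BrCc1ccccc1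
Why: Williamson ether synthesis; the 2-hydroxyl is hydrogen-bonded to the formyl group and its phenoxide is the least nucleophilic, so about two equivalents of benzyl bromide should take the 4- and 5-hydroxyls and leave it free.

Step 2
Reactants: 2 4,5-bis(benzyloxy)-2-hydroxybenzaldehyde
Product: 3 4,5-bis(benzyloxy)-2-(methoxymethoxy)benzaldehyde (ArCHO)
Conditions: MOMCl, i-Pr2NEt, CH2Cl2, 0 °C → rt
Reagents that add atoms: chloromethyl methyl ether, COCCl
Why: O-alkylation of the remaining phenol to the MOM acetal, which is stable to the bases, hydride and carbene chemistry ahead and is removed by acid where the phenol is needed.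

Step 3
Reactants: 3 ArCHO; 4 dimethyl malonate
Product: 5 dimethyl 2-(Ar-methylidene)propanedioate
Conditions: piperidine (cat.), AcOH (cat.), toluene, reflux, azeotropic removal of water
Reagents that add atoms: none
Why: Knoevenagel condensation under piperidinium acetate catalysis; the trisubstituted alkene has no geometry to control.

Step 4
Reactants: 3 ArCHO
Product: 6 ArCH2OH, [4,5-bis(benzyloxy)-2-(methoxymethoxy)phenyl]methanol
Conditions: NaBH4, MeOH–THF, 0 °C
Reagents that add atoms: none
Why: Hydride reduction of the aldehyde; nothing else in 3 is reduced by NaBH4.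

Step 5
Reactants: 6 ArCH2OH; 7 (1R,4R,5R)-4,7,7-trimethyl-6-thiabicyclo[3.2.1]octane (isothiocineole)
Product: 9 (1R,4R,5R)-6-(ArCH2)-4,7,7-trimethyl-6-thiabicyclo[3.2.1]octan-6-ium tetrafluoroborate (S-benzyl group exo), via benzylic chloride 8 (not isolated)
Conditions: MsCl, LiCl, 2,4,6-collidine, DMF, 0 °C; then 7, NaBF4, acetone, 0 °C → rt; salt stored cold
Reagents that add atoms: sodium tetrafluoroborate, [Na+].F[B-](F)(F)F
Why: The alcohol is converted to the chloride under buffered conditions that spare the MOM ether, and the activated benzylic chloride alkylates the sulfide. The tetrafluoroborate counter-ion cannot reverse the alkylation, and attack on the exo lone pair should give one configuration at sulfur.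

Step 6
Reactants: 9 sulfonium tetrafluoroborate; 5 dimethyl 2-(Ar-methylidene)propanedioate
Product: 10 dimethyl (2S,3S)-2,3-bis(Ar)cyclopropane-1,1-dicarboxylate
Conditions: t-BuOK, THF, −78 °C; then 5, −78 → −20 °C
Reagents that add atoms: none
Why: Sulfur-ylide cyclopropanation (Michael-initiated ring closure): the benzylide adds to the alkylidenemalonate and the malonate anion displaces the sulfide with inversion. Betaine formation is reversible and closure through the anti conformer should give the trans-diaryl product. The bicyclic sulfide shields one face of the ylide carbon and so sets that centre, from which the second follows.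

Step 7
Reactants: 10 dimethyl (2S,3S)-2,3-bis(Ar)cyclopropane-1,1-dicarboxylate
Product: 11 (2S,3S)-2,3-bis(Ar)-1-(methoxycarbonyl)cyclopropane-1-carboxylic acid
Conditions: KOH (1.1 equiv), MeOH–THF–H2O, rt → 40 °C; then aq. KHSO4 to pH 4, 0 °C
Reagents that add atoms: potassium hydroxide, [K+].[OH-]
Why: Saponification with one equivalent of hydroxide; the two esters are homotopic through the C2 axis, so only one mono-acid can form, and the carboxylate slows the second hydrolysis.

Step 8
Reactants: 11 (2S,3S)-2,3-bis(Ar)-1-(methoxycarbonyl)cyclopropane-1-carboxylic acid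
Product: 13 methyl (2S,3S)-2,3-bis(Ar)-1-(2-diazoacetyl)cyclopropane-1-carboxylate, via acid chloride 12 (not isolated)
Conditions: 1-chloro-N,N,2-trimethylprop-1-en-1-amine, CH2Cl2, 0 °C; then CH2N2 (excess), Et2O, 0 °C
Reagents that add atoms: diazomethane, C=[N+]=[N-]
Why: First half of the Arndt–Eistert homologation: the α-chloroenamine forms the acid chloride without free HCl, which spares the MOM ethers and the donor–acceptor cyclopropane. Diazomethane is then acylated, a second equivalent taking up the HCl.

Step 9
Reactants: 13 methyl (2S,3S)-2,3-bis(Ar)-1-(2-diazoacetyl)cyclopropane-1-carboxylate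
Product: 14 methyl (2S,3S)-2,3-bis(Ar)-1-(2-methoxy-2-oxoethyl)cyclopropane-1-carboxylate
Conditions: PhCO2Ag (10 mol %), Et3N, MeOH–THF, rt, sonication
Reagents that add atoms: methanol, CO
Why: Wolff rearrangement: silver-induced loss of nitrogen with migration of the cyclopropyl carbon gives a ketene that methanol traps as the homologated ester; the migrating carbon is not a stereocentre.

Step 10
Reactants: 14 methyl (2S,3S)-2,3-bis(Ar)-1-(2-methoxy-2-oxoethyl)cyclopropane-1-carboxylate
Product: 16 methyl (2S,3S)-2,3-bis(Ar)-1-(1-diazo-2-methoxy-2-oxoethyl)cyclopropane-1-carboxylate, via trifluoroacetyl ester 15 (not isolated)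
Conditions: LiHMDS, THF, −78 °C, then CF3CO2CH2CF3; then 4-acetamidobenzenesulfonyl azide, Et3N, MeCN, rt
Reagents that add atoms: 4-acetamidobenzenesulfonyl azide, CC(=O)Nc1ccc(cc1)S(=O)(=O)N=[N+]=[N-]
Why: Deacylative diazo transfer of the Regitz type: the side-chain methylene is the only enolisable position, its lithium enolate is trifluoroacetylated, and the sulfonyl azide then transfers the diazo group with loss of the trifluoroacetyl group.

Step 11
Reactants: 16 methyl (2S,3S)-2,3-bis(Ar)-1-(1-diazo-2-methoxy-2-oxoethyl)cyclopropane-1-carboxylate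
Product: 17 dimethyl (3S,4S)-3,4-bis(Ar)cyclobut-1-ene-1,2-dicarboxylate (kept as a cold solution and used at once)
Conditions: Rh2(OPiv)4 (1 mol %), toluene, slow addition of 16, −40 → −15 °C
Reagents that add atoms: none
Why: The dirhodium tetracarboxylate takes up the diazo carbon and nitrogen is lost, giving an electrophilic rhodium carbenoid flanked by its ester and the quaternary cyclopropane carbon. One of the two ring bonds from that quaternary carbon to an aryl-bearing carbon then migrates to the carbenoid carbon as rhodium leaves, which forms the new ring bond (C1–C4 of the target) and the C1=C2 alkene. The closest known reaction is the ring expansion of α-cyclopropyl α-diazo esters to cyclobut-1-enecarboxylates under dirhodium or silver catalysis. The four-membered ring is closed by ring enlargement, a 1,2-alkyl shift that inserts the carbene carbon into a cyclopropane bond, not by an end-to-end cyclisation. No stereocentre is created: the migrating benzylic carbon moves with retention and the other is untouched, so both keep their configuration and the aryl groups stay trans. Regiochemistry is not an issue because either bond gives the same C2-symmetric 17. The selectivity needed is ring expansion over fragmentation to alkyne and stilbene and over attack on the cis aryl ring or its MOM oxygen; the metal-bound carbenoid and the electron-rich migrating carbon should secure it. The pivalate catalyst is chosen because it is soluble and active at low temperature, which matters since 17 is expected to undergo conrotatory opening to the bis(arylidene)succinate on warming.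

Step 12
Reactants: 17 dimethyl (3S,4S)-3,4-bis(Ar)cyclobut-1-ene-1,2-dicarboxylate (cold toluene solution)
Product: 18 dimethyl (1R,2R,3R,4R)-3,4-bis(Ar)cyclobutane-1,2-dicarboxylate
Conditions: SmI2 (2.5 equiv), MeOH, THF, −78 °C; the solution of 17 is added to the reductant
Reagents that add atoms: none
Why: Conjugate reduction of the enediester by two single-electron transfers from SmI2 with protonation by methanol, at a temperature at which the cyclobutene cannot open. The first proton should enter C1 anti to the C4 aryl group and the second should enter C2 anti to the C3 aryl group, which also gives the trans diester, so each ester ends up cis to its neighbouring aryl group. The assignment is secured in step 13, where only this isomer can close both lactones.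

Step 13
Reactants: 18 dimethyl (1R,2R,3R,4R)-3,4-bis(Ar)cyclobutane-1,2-dicarboxylate
Product: 20 bis-lactone in which each carboxyl is closed onto the ortho oxygen of the cis aryl group on the adjacent carbon (anti head-to-head coumarin-dimer skeleton; cyclobutane centres R,R,R,R as in 18), via bis-phenol diester 19 (not isolated)
Conditions: methanolic HCl, THF, 40 °C; then p-TsOH·H2O (cat.), toluene, 80 °C, removal of MeOH, argon
Reagents that add atoms: none
Why: Acidic methanolysis removes the MOM acetals and acid-catalysed transesterification closes two six-membered aryl lactones, driven by loss of methanol. Only an ester cis to its ortho-hydroxyaryl neighbour can close, so the neutral C2-symmetric bis-lactone is formed from the (1R,2R) isomer alone and separates from any epimer that keeps a phenol. From here C1 and C2 are locked.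

Step 14
Reactants: 21 (2R)-3-(3,4-dihydroxyphenyl)-2-hydroxypropanoic acid (danshensu)
Product: 22 benzyl (2R)-3-[3,4-bis(benzyloxy)phenyl]-2-hydroxypropanoate
Conditions: BnBr (3.3 equiv), K2CO3, DMF, rt, argon
Reagents that add atoms: benzyl bromide, BrCc1ccccc1
Why: Carbonate deprotonates the acid and the two phenols but not the secondary alcohol, so SN2 benzylation gives the ester and both ethers and leaves the hydroxyl free; the stereocentre is not involved.

Step 15
Reactants: 20 bis-lactone; 22 benzyl (2R)-3-[3,4-bis(benzyloxy)phenyl]-2-hydroxypropanoate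
Product: 23 bis{(2R)-1-(benzyloxy)-3-[3,4-bis(benzyloxy)phenyl]-1-oxopropan-2-yl} (1R,2R,3R,4R)-3,4-bis{4,5-bis(benzyloxy)-2-[(trifluoromethanesulfonyl)oxy]phenyl}cyclobutane-1,2-dicarboxylate
Conditions: 22 (2.4 equiv), NaHMDS (2.2 equiv), THF, −78 °C; then 20, −78 → −30 °C; then PhNTf2 (2.6 equiv), −30 → 0 °C
Reagents that add atoms: N-phenylbis(trifluoromethanesulfonimide), O=S(=O)(N(c1ccccc1)S(=O)(=O)C(F)(F)F)C(F)(F)F
Why: Transacylation: the sodium alkoxide of 22 adds to each aryl lactone and expels a phenoxide, a much weaker base, so opening is favoured in THF, as in the known opening of coumarin dimers by nucleophiles. Triflation of the phenoxide in the same flask prevents re-closure. Low temperature and the absence of excess base protect C1, C2 and the lactate centres, and the side-chain stereocentre is retained because only its oxygen reacts.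

Step 16
Reactants: 23 bis(aryl triflate) tetraester
Product: 24 bis{(2R)-1-(benzyloxy)-3-[3,4-bis(benzyloxy)phenyl]-1-oxopropan-2-yl} (1R,2R,3R,4R)-3,4-bis[3,4-bis(benzyloxy)phenyl]cyclobutane-1,2-dicarboxylate
Conditions: Pd(OAc)2 (10 mol %), dppf (12 mol %), HCO2H, Et3N, DMF, 70 °C
Reagents that add atoms: none
Why: Palladium-catalysed reduction of aryl triflates by formate: oxidative addition of zerovalent palladium, exchange of triflate for formate, loss of CO2 and reductive elimination of Ar–H. The buffered amine is too weak to epimerise the ester centres.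

Step 17
Reactants: 24 decabenzyl-protected target
Product: 25 (2R,2'R)-2,2'-{[(1R,2R,3R,4R)-3,4-bis(3,4-dihydroxyphenyl)cyclobutane-1,2-dicarbonyl]bis(oxy)}bis[3-(3,4-dihydroxyphenyl)propanoic acid]
Conditions: H2 (1 atm), 10% Pd/C, THF–MeOH, rt
Reagents that add atoms: none
Why: Hydrogenolysis of eight benzyl ethers and two benzyl esters under neutral conditions; the cyclobutane C–C bonds and the non-benzylic acyloxy C–O bonds are not cleaved, and no stereocentre is touched.

Compound list

1 | 2,4,5-trihydroxybenzaldehyde | O=Cc1cc(O)c(O)cc1O | starting material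
2 | 4,5-bis(benzyloxy)-2-hydroxybenzaldehyde | O=Cc1cc(OCc2ccccc2)c(OCc2ccccc2)cc1O | intermediate
3 | 4,5-bis(benzyloxy)-2-(methoxymethoxy)benzaldehyde | O=Cc1cc(OCc2ccccc2)c(OCc2ccccc2)cc1OCOC | intermediate
4 | dimethyl malonate | COC(=O)CC(=O)OC | starting material
5 | dimethyl 2-{[4,5-bis(benzyloxy)-2-(methoxymethoxy)phenyl]methylidene}propanedioate | COC(=O)C(=Cc1cc(OCc2ccccc2)c(OCc2ccccc2)cc1OCOC)C(=O)OC | intermediate
6 | [4,5-bis(benzyloxy)-2-(methoxymethoxy)phenyl]methanol | OCc1cc(OCc2ccccc2)c(OCc2ccccc2)cc1OCOC | intermediate
7 | (1R,4R,5R)-4,7,7-trimethyl-6-thiabicyclo[3.2.1]octane (isothiocineole) | C[C@@H]1CC[C@@H]2C[C@H]1SC2(C)C | starting material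
8 | 1,2-bis(benzyloxy)-4-(chloromethyl)-5-(methoxymethoxy)benzene | ClCc1cc(OCc2ccccc2)c(OCc2ccccc2)cc1OCOC | intermediate
9 | (1R,4R,5R)-6-{[4,5-bis(benzyloxy)-2-(methoxymethoxy)phenyl]methyl}-4,7,7-trimethyl-6-thiabicyclo[3.2.1]octan-6-ium tetrafluoroborate, S-benzyl group exo (syn to the one-carbon bridge) | C[C@@H]1CC[C@@H]2C[C@H]1[S@@+](Cc1cc(OCc3ccccc3)c(OCc3ccccc3)cc1OCOC)C2(C)C.F[B-](F)(F)F | intermediate
10 | dimethyl (2S,3S)-2,3-bis[4,5-bis(benzyloxy)-2-(methoxymethoxy)phenyl]cyclopropane-1,1-dicarboxylate | COC(=O)C1(C(=O)OC)[C@H](c2cc(OCc3ccccc3)c(OCc3ccccc3)cc2OCOC)[C@H]1c1cc(OCc2ccccc2)c(OCc2ccccc2)cc1OCOC | intermediate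
11 | (2S,3S)-2,3-bis[4,5-bis(benzyloxy)-2-(methoxymethoxy)phenyl]-1-(methoxycarbonyl)cyclopropane-1-carboxylic acid | COC(=O)C1(C(=O)O)[C@H](c2cc(OCc3ccccc3)c(OCc3ccccc3)cc2OCOC)[C@H]1c1cc(OCc2ccccc2)c(OCc2ccccc2)cc1OCOC | intermediate
12 | methyl (2S,3S)-2,3-bis[4,5-bis(benzyloxy)-2-(methoxymethoxy)phenyl]-1-(chlorocarbonyl)cyclopropane-1-carboxylate | COC(=O)C1(C(=O)Cl)[C@H](c2cc(OCc3ccccc3)c(OCc3ccccc3)cc2OCOC)[C@H]1c1cc(OCc2ccccc2)c(OCc2ccccc2)cc1OCOC | intermediate
13 | methyl (2S,3S)-2,3-bis[4,5-bis(benzyloxy)-2-(methoxymethoxy)phenyl]-1-(2-diazoacetyl)cyclopropane-1-carboxylate | COC(=O)C1(C(=O)C=[N+]=[N-])[C@H](c2cc(OCc3ccccc3)c(OCc3ccccc3)cc2OCOC)[C@H]1c1cc(OCc2ccccc2)c(OCc2ccccc2)cc1OCOC | intermediate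
14 | methyl (2S,3S)-2,3-bis[4,5-bis(benzyloxy)-2-(methoxymethoxy)phenyl]-1-(2-methoxy-2-oxoethyl)cyclopropane-1-carboxylate | COC(=O)CC1(C(=O)OC)[C@H](c2cc(OCc3ccccc3)c(OCc3ccccc3)cc2OCOC)[C@H]1c1cc(OCc2ccccc2)c(OCc2ccccc2)cc1OCOC | intermediate
15 | methyl (2S,3S)-2,3-bis[4,5-bis(benzyloxy)-2-(methoxymethoxy)phenyl]-1-(4,4,4-trifluoro-1-methoxy-1,3-dioxobutan-2-yl)cyclopropane-1-carboxylate (side-chain carbon unassigned, largely enolised) | COC(=O)C(C(=O)C(F)(F)F)C1(C(=O)OC)[C@H](c2cc(OCc3ccccc3)c(OCc3ccccc3)cc2OCOC)[C@H]1c1cc(OCc2ccccc2)c(OCc2ccccc2)cc1OCOC | intermediate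
16 | methyl (2S,3S)-2,3-bis[4,5-bis(benzyloxy)-2-(methoxymethoxy)phenyl]-1-(1-diazo-2-methoxy-2-oxoethyl)cyclopropane-1-carboxylate | COC(=O)C(=[N+]=[N-])C1(C(=O)OC)[C@H](c2cc(OCc3ccccc3)c(OCc3ccccc3)cc2OCOC)[C@H]1c1cc(OCc2ccccc2)c(OCc2ccccc2)cc1OCOC | intermediate
17 | dimethyl (3S,4S)-3,4-bis[4,5-bis(benzyloxy)-2-(methoxymethoxy)phenyl]cyclobut-1-ene-1,2-dicarboxylate | COC(=O)C1=C(C(=O)OC)[C@H](c2cc(OCc3ccccc3)c(OCc3ccccc3)cc2OCOC)[C@H]1c1cc(OCc2ccccc2)c(OCc2ccccc2)cc1OCOC | intermediate
18 | dimethyl (1R,2R,3R,4R)-3,4-bis[4,5-bis(benzyloxy)-2-(methoxymethoxy)phenyl]cyclobutane-1,2-dicarboxylate | COC(=O)[C@H]1[C@H](C(=O)OC)[C@H](c2cc(OCc3ccccc3)c(OCc3ccccc3)cc2OCOC)[C@H]1c1cc(OCc2ccccc2)c(OCc2ccccc2)cc1OCOC | intermediate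
19 | dimethyl (1R,2R,3R,4R)-3,4-bis[4,5-bis(benzyloxy)-2-hydroxyphenyl]cyclobutane-1,2-dicarboxylate | COC(=O)[C@H]1[C@H](C(=O)OC)[C@H](c2cc(OCc3ccccc3)c(OCc3ccccc3)cc2O)[C@H]1c1cc(OCc2ccccc2)c(OCc2ccccc2)cc1O | intermediate
20 | 2,3,10,11-tetrakis(benzyloxy)-6a,6b,12b,12c-tetrahydrocyclobuta[1,2-c:4,3-c']dichromene-6,7-dione, the anti head-to-head bis-lactone of 19; both lactones cis-fused on opposite faces, cyclobutane centres R,R,R,R in the numbering of 18 | O=C1Oc2cc(OCc3ccccc3)c(OCc3ccccc3)cc2[C@H]4[C@@H]1[C@@H]1C(=O)Oc2cc(OCc3ccccc3)c(OCc3ccccc3)cc2[C@@H]14 | intermediate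
21 | (2R)-3-(3,4-dihydroxyphenyl)-2-hydroxypropanoic acid (danshensu) | O[C@H](Cc1ccc(O)c(O)c1)C(=O)O | starting material
22 | benzyl (2R)-3-[3,4-bis(benzyloxy)phenyl]-2-hydroxypropanoate | O[C@H](Cc1ccc(OCc2ccccc2)c(OCc2ccccc2)c1)C(=O)OCc1ccccc1 | intermediate
23 | bis{(2R)-1-(benzyloxy)-3-[3,4-bis(benzyloxy)phenyl]-1-oxopropan-2-yl} (1R,2R,3R,4R)-3,4-bis{4,5-bis(benzyloxy)-2-[(trifluoromethanesulfonyl)oxy]phenyl}cyclobutane-1,2-dicarboxylate | O=C(O[C@H](Cc1ccc(OCc2ccccc2)c(OCc2ccccc2)c1)C(=O)OCc1ccccc1)[C@H]1[C@H](C(=O)O[C@H](Cc2ccc(OCc3ccccc3)c(OCc3ccccc3)c2)C(=O)OCc2ccccc2)[C@H](c2cc(OCc3ccccc3)c(OCc3ccccc3)cc2OS(=O)(=O)C(F)(F)F)[C@H]1c1cc(OCc2ccccc2)c(OCc2ccccc2)cc1OS(=O)(=O)C(F)(F)F | intermediate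
24 | bis{(2R)-1-(benzyloxy)-3-[3,4-bis(benzyloxy)phenyl]-1-oxopropan-2-yl} (1R,2R,3R,4R)-3,4-bis[3,4-bis(benzyloxy)phenyl]cyclobutane-1,2-dicarboxylate | O=C(O[C@H](Cc1ccc(OCc2ccccc2)c(OCc2ccccc2)c1)C(=O)OCc1ccccc1)[C@H]1[C@H](C(=O)O[C@H](Cc2ccc(OCc3ccccc3)c(OCc3ccccc3)c2)C(=O)OCc2ccccc2)[C@H](c2ccc(OCc3ccccc3)c(OCc3ccccc3)c2)[C@H]1c1ccc(OCc2ccccc2)c(OCc2ccccc2)c1 | intermediate
25 | (2R,2'R)-2,2'-{[(1R,2R,3R,4R)-3,4-bis(3,4-dihydroxyphenyl)cyclobutane-1,2-dicarbonyl]bis(oxy)}bis[3-(3,4-dihydroxyphenyl)propanoic acid] | O=C(O[C@H](Cc1ccc(O)c(O)c1)C(=O)O)[C@H]1[C@H](C(=O)O[C@H](Cc2ccc(O)c(O)c2)C(=O)O)[C@H](c2ccc(O)c(O)c2)[C@H]1c1ccc(O)c(O)c1 | target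

Total: 17 steps. Longest linear sequence: 15 steps (1, 2, 4 to 13, 15 to 17).

Least certain steps

Step 11 (key step). The carbenoid may be diverted before the ring bond migrates, by fragmentation to alkyne and stilbene or by attack on the cis aryl ring or its MOM oxygen. Alternatively, nitrogen may be lost only at temperatures at which the cyclobutene already opens to the diene. The fallback gives up ring expansion for a photochemical entry to the same bis-lactone and sets out from 2. Wittig olefination of 2 with ethyl (triphenylphosphoranylidene)acetate in hot N,N-diethylaniline, with lactonisation in the same flask, should give 6,7-bis(benzyloxy)coumarin F1. Benzophenone-sensitised irradiation of F1 in benzene is expected to favour the anti head-to-head dimer, that is 20 together with its enantiomer F2. The racemate rejoins the route at 20. After step 15 the antipodal series is removed by chromatography as the diastereomeric tetraester F3, the (1S,2S,3S,4S) isomer of 23. This costs reagent control of C3/C4 and half the material.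

Step 12. Facial selectivity in the second protonation may be poor, because the C2 enolate has the C1 ester on one face and the C3 aryl group on the other. The radical anion of the cyclobutene may also open before it is protonated. The fallback replaces kinetic control by a lactone-driven correction; it sets out from 18 as obtained and returns at 20. The C2 epimer of 18, dimethyl (1R,2S,3R,4R)-3,4-bis[4,5-bis(benzyloxy)-2-(methoxymethoxy)phenyl]cyclobutane-1,2-dicarboxylate F4, can close only one lactone under the conditions of step 13 and should give the mono-lactone methyl ester F5, which keeps one phenol and is easily separated from 20. Heating F5 with DBU in toluene with removal of methanol should epimerise the free ester centre, the other being held by its cis-fused lactone, and close the second lactone to 20.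

Step 15. Opening may be incomplete if the lactone re-closes before triflation, the alkoxide of 22 may condense with itself, and alkoxide may epimerise C1/C2 once the lactone lock is released. The fallback reverses the roles of acid and alcohol; it sets out from 20 and returns at 23. Sodium allyloxide (allyl alcohol, NaHMDS) opens 20 far more easily than a hindered alkoxide, and trapping with PhNTf2 should give diallyl (1R,2R,3R,4R)-3,4-bis{4,5-bis(benzyloxy)-2-[(trifluoromethanesulfonyl)oxy]phenyl}cyclobutane-1,2-dicarboxylate F6. Deallylation with Pd(PPh3)4 and morpholine at room temperature gives the dicarboxylic acid F7 without base strong enough to epimerise it. Steglich esterification of F7 with 22 (EDC, DMAP, CH2Cl2, 0 °C) then gives 23.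

Step 6. The very electron-rich benzylsulfonium salt 9 may ionise on storage or during ylide formation, and reversible betaine formation may erode the enantioselectivity. The fallback generates the same ylide catalytically from a metal carbene, so that 9 is never handled; it sets out from 3 and returns at 10. Condensation of 3 with tosylhydrazide gives the tosylhydrazone F8. Its sodium salt (NaOMe), warmed to 40 °C in toluene with a phase-transfer salt, releases the aryldiazomethane F9 slowly. Rh2(OAc)4 transfers the carbene to sulfide 7 (20 mol %), and the resulting ylide cyclopropanates 5 to 10 and returns 7.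

Further compounds

F1 | step 11 | 6,7-bis(benzyloxy)-2H-chromen-2-one | O=C1C=Cc2cc(OCc3ccccc3)c(OCc3ccccc3)cc2O1
F2 | step 11 | enantiomer of 20 (cyclobutane centres S,S,S,S) | O=C1Oc2cc(OCc3ccccc3)c(OCc3ccccc3)cc2[C@@H]4[C@H]1[C@H]1C(=O)Oc2cc(OCc3ccccc3)c(OCc3ccccc3)cc2[C@H]14
F3 | step 11 | bis{(2R)-1-(benzyloxy)-3-[3,4-bis(benzyloxy)phenyl]-1-oxopropan-2-yl} (1S,2S,3S,4S)-3,4-bis{4,5-bis(benzyloxy)-2-[(trifluoromethanesulfonyl)oxy]phenyl}cyclobutane-1,2-dicarboxylate | O=C(O[C@H](Cc1ccc(OCc2ccccc2)c(OCc2ccccc2)c1)C(=O)OCc1ccccc1)[C@@H]1[C@@H](C(=O)O[C@H](Cc2ccc(OCc3ccccc3)c(OCc3ccccc3)c2)C(=O)OCc2ccccc2)[C@@H](c2cc(OCc3ccccc3)c(OCc3ccccc3)cc2OS(=O)(=O)C(F)(F)F)[C@@H]1c1cc(OCc2ccccc2)c(OCc2ccccc2)cc1OS(=O)(=O)C(F)(F)F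
F4 | step 12 | dimethyl (1R,2S,3R,4R)-3,4-bis[4,5-bis(benzyloxy)-2-(methoxymethoxy)phenyl]cyclobutane-1,2-dicarboxylate | COC(=O)[C@H]1[C@@H](C(=O)OC)[C@H](c2cc(OCc3ccccc3)c(OCc3ccccc3)cc2OCOC)[C@H]1c1cc(OCc2ccccc2)c(OCc2ccccc2)cc1OCOC
F5 | step 12 | mono-lactone methyl ester: C1 carboxyl closed onto the C4 aryl group, C2 methyl ester cis to the lactone carbonyl, free phenol on the C3 aryl group | O=C1Oc2cc(OCc3ccccc3)c(OCc3ccccc3)cc2[C@H]4[C@@H]1[C@@H](C(=O)OC)[C@@H]4c1cc(OCc2ccccc2)c(OCc2ccccc2)cc1O
F6 | step 15 | diallyl (1R,2R,3R,4R)-3,4-bis{4,5-bis(benzyloxy)-2-[(trifluoromethanesulfonyl)oxy]phenyl}cyclobutane-1,2-dicarboxylate | C=CCOC(=O)[C@H]1[C@H](C(=O)OCC=C)[C@H](c2cc(OCc3ccccc3)c(OCc3ccccc3)cc2OS(=O)(=O)C(F)(F)F)[C@H]1c1cc(OCc2ccccc2)c(OCc2ccccc2)cc1OS(=O)(=O)C(F)(F)F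
F7 | step 15 | (1R,2R,3R,4R)-3,4-bis{4,5-bis(benzyloxy)-2-[(trifluoromethanesulfonyl)oxy]phenyl}cyclobutane-1,2-dicarboxylic acid | OC(=O)[C@H]1[C@H](C(=O)O)[C@H](c2cc(OCc3ccccc3)c(OCc3ccccc3)cc2OS(=O)(=O)C(F)(F)F)[C@H]1c1cc(OCc2ccccc2)c(OCc2ccccc2)cc1OS(=O)(=O)C(F)(F)F
F8 | step 6 | N'-{(E)-[4,5-bis(benzyloxy)-2-(methoxymethoxy)phenyl]methylidene}-4-methylbenzenesulfonohydrazide | COCOc1cc(OCc2ccccc2)c(OCc2ccccc2)cc1/C=N/NS(=O)(=O)c1ccc(C)cc1
F9 | step 6 | 1,2-bis(benzyloxy)-4-(diazomethyl)-5-(methoxymethoxy)benzene | COCOc1cc(OCc2ccccc2)c(OCc2ccccc2)cc1C=[N+]=[N-]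
A1 | alternative 1 | (1R,2R,3R,4R)-3,4-bis[3,4-bis(benzyloxy)phenyl]-N,N'-di(quinolin-8-yl)cyclobutane-1,2-dicarboxamide | O=C(Nc1cccc2cccnc12)[C@H]1[C@H](C(=O)Nc2cccc3cccnc23)[C@H](c2ccc(OCc3ccccc3)c(OCc3ccccc3)c2)[C@H]1c1ccc(OCc2ccccc2)c(OCc2ccccc2)c1
A2 | alternative 1 | (1R,2R)-N,N'-di(quinolin-8-yl)cyclobutane-1,2-dicarboxamide | O=C(Nc1cccc2cccnc12)[C@H]1[C@H](C(=O)Nc2cccc3cccnc23)CC1
A3 | alternative 1 | 1,2-bis(benzyloxy)-4-iodobenzene | Ic1ccc(OCc2ccccc2)c(OCc2ccccc2)c1
A4 | alternative 2 | (1E,3Z,5Z,7E)-1,8-bis[4,5-bis(benzyloxy)-2-(methoxymethoxy)phenyl]octa-1,3,5,7-tetraene | COCOc1cc(OCc2ccccc2)c(OCc2ccccc2)cc1/C=C/C=C\C=C/C=C/c1cc(OCc2ccccc2)c(OCc2ccccc2)cc1OCOC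
A5 | alternative 2 | cis-fused trans-7,8-bis[4,5-bis(benzyloxy)-2-(methoxymethoxy)phenyl]bicyclo[4.2.0]octa-2,4-diene | C2=C[C@H]1[C@@H](C=C2)[C@H](c2cc(OCc3ccccc3)c(OCc3ccccc3)cc2OCOC)[C@H]1c1cc(OCc2ccccc2)c(OCc2ccccc2)cc1OCOC
A6 | alternative 3 | (E)-3,3',4,4'-tetrakis(benzyloxy)stilbene | O(Cc1ccccc1)c1ccc(/C=C/c2ccc(OCc3ccccc3)c(OCc3ccccc3)c2)cc1OCc1ccccc1
A7 | alternative 3 | bis{(2R)-1-(benzyloxy)-3-[3,4-bis(benzyloxy)phenyl]-1-oxopropan-2-yl} (2E)-but-2-enedioate | O=C(/C=C/C(=O)O[C@H](Cc1ccc(OCc2ccccc2)c(OCc2ccccc2)c1)C(=O)OCc1ccccc1)O[C@H](Cc1ccc(OCc2ccccc2)c(OCc2ccccc2)c1)C(=O)OCc1ccccc1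
A8 | alternative 3 | decabenzyl-protected target, identical with 24 | O=C(O[C@H](Cc1ccc(OCc2ccccc2)c(OCc2ccccc2)c1)C(=O)OCc1ccccc1)[C@H]1[C@H](C(=O)O[C@H](Cc2ccc(OCc3ccccc3)c(OCc3ccccc3)c2)C(=O)OCc2ccccc2)[C@H](c2ccc(OCc3ccccc3)c(OCc3ccccc3)c2)[C@H]1c1ccc(OCc2ccccc2)c(OCc2ccccc2)c1
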